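**Plan**

- Cuts: the ten O‑benzyl bonds come off last. C3–O of the lower unit goes back to C3–Si. O1–C2 and C3–C4 of the lower ring C are cut together (retro oxa‑[4+2]) into a ring‑A o‑quinone methide and an (E)‑styrylsilane on ring B. The C4(upper)–C2'(lower ring B) bond is cut (retro Friedel–Crafts) to the flavan‑3,4‑diol from (+)‑dihydrorobinetin and 5‑bromopyrogallol.
- Forward order: the upper rings A, C and B are bought with dihydrorobinetin. The lower ring B is joined to upper C4, and its bromine becomes an ethynyl and then an (E)‑silylvinyl arm. The lower ring A arrives in the cycloaddition, and ring C is the only ring that is made.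
- Enabling feature: in the lower unit O1 and C4 sit ortho on ring A (on C8a and C4a), so O1=C8a–C4a=C4 can exist as an o‑quinone methide, stabilised by the 7‑oxygen para to C4. C2=C3 is a styrene bond polarised by the trioxygenated ring B and by silicon on C3.
- Stereochemistry: upper C2 and C3 come from the chiral pool, upper C4 from attack anti to the 3‑OH. Lower C2/C3 trans comes from the (E)‑alkene, C4 from endo approach, and the absolute sense from a chiral imidodiphosphoric acid. C3–Si becomes C3–OH with retention.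

Key step: step 8

Assumptions: (+)‑dihydrorobinetin of (2R,3R) configuration is taken as a purchasable natural product; the chiral imidodiphosphoric acid is used as the antipode that leads to the (4R) adduct, the sense being checked in a first trial.

**Route**

Step 1
Reactants: 1 (+)‑dihydrorobinetin
Product: 2 tetra‑O‑benzyl dihydrorobinetin
Conditions: BnBr (4.4 equiv), K2CO3, DMF, rt, argon
Reagents that add atoms: benzyl bromide, BrCc1ccccc1
Why: Williamson etherification of the four phenols, the 3‑OH not being deprotonated by K2CO3; no new stereocentre, and the 2,3‑trans arrangement is the stable one.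

Step 2
Reactants: 2 tetra‑O‑benzyl dihydrorobinetin
Product: 3 tetra‑O‑benzyl flavan‑3,4‑diol
Conditions: NaBH4, THF/MeOH, 0 °C
Reagents that add atoms: none
Why: Borohydride reduction of the C4 ketone, where axial hydride delivery on the half‑chair should give the equatorial 4‑OH trans to the 3‑OH (4R), the usual outcome for 2,3‑trans dihydroflavonols.

Step 3
Reactants: 4 5‑bromo‑1,2,3‑trimethoxybenzene
Product: 5 5‑bromopyrogallol
Conditions: BBr3, CH2Cl2, −78 °C → rt; then H2O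
Reagents that add atoms: none
Why: Lewis‑acid‑mediated cleavage of aryl methyl ethers by bromide attack on the O‑methyl groups, the aryl bromide being inert.

Step 4
Reactants: 3 tetra‑O‑benzyl flavan‑3,4‑diol; 5 5‑bromopyrogallol
Product: 6 4‑aryl flavan‑3‑ol (bromotriol)
Conditions: 5 (5 equiv), BF3·OEt2 (cat.), dioxane/CH2Cl2, 0 °C → rt, slow addition of 3
Reagents that add atoms: none
Why: Friedel–Crafts‑type arylation of the flavan‑4‑yl cation (biomimetic interflavanyl bond formation), where the cation para to the 7‑benzyloxy group is taken by the only kind of free ring position of 5 (ortho and para to OH) from the face anti to the 3‑OH, so that the 3,4‑trans (4S) adduct should prevail.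

Step 5
Reactants: 6 4‑aryl flavan‑3‑ol (bromotriol)
Product: 7 octabenzyl aryl bromide
Conditions: NaH, BnBr, DMF, 0 °C → rt
Reagents that add atoms: benzyl bromide, BrCc1ccccc1
Why: Williamson etherification of the three phenoxides and of the secondary alkoxide at C3, with no stereocentre touched.

Step 6
Reactants: 7 octabenzyl aryl bromide; 8 ethynyltrimethylsilane
Product: 10 aryl alkyne (ethynyl in place of bromine), via silylalkyne 9 (not isolated)
Conditions: PdCl2(MeCN)2 (3 mol %), XPhos (9 mol %), Cs2CO3, MeCN/THF, 70 °C; then K2CO3 (cat.), MeOH, rt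
Reagents that add atoms: none
Why: Copper‑free Sonogashira coupling with a bulky biarylphosphine, suited to the hindered electron‑rich aryl bromide, followed by methanolysis of the alkynyl–silicon bond.

Step 7
Reactants: 10 aryl alkyne
Product: 11 (E)‑styryl disiloxane
Conditions: HSiMe2OSiMe3 (1.5 equiv), Pt2(dvtms)3 (0.5 mol %), P(t‑Bu)3 (1 mol %), THF, rt
Reagents that add atoms: 1,1,1,3,3‑pentamethyldisiloxane, C[SiH](C)O[Si](C)(C)C
Why: Hydrosilylation of a terminal alkyne with zerovalent platinum, where syn addition with silicon on the terminal carbon (favoured by the bulky phosphine and the ortho‑substituted aryl group) should give the (E)‑alkenylsilane.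

Step 8
Reactants: 11 (E)‑styryl disiloxane; 12 4‑(benzyloxy)‑2‑hydroxybenzaldehyde
Product: 14 3‑silyl‑4‑benzyloxyflavan cycloadduct, via o‑quinone methide 13 (not isolated)
Conditions: 12 (1.5 equiv), BnOH (2 equiv), BINOL‑derived imidodiphosphoric acid (10 mol %, the antipode that gives the (4R) adduct), 5 Å MS, CH2Cl2/cyclohexane, 0 °C → rt
Reagents that add atoms: benzyl alcohol, OCc1ccccc1
Why: Proposed new method: the acid condenses 12 with benzyl alcohol to the O‑benzyl oxocarbenium ion, which is the protonated form of the 4‑benzyloxy o‑quinone methide 13 (the 1‑oxadiene O1=C8a–C4a=C4 of ring A), and this should add across C2=C3 of 11 in an inverse‑electron‑demand oxa‑Diels–Alder reaction with C3–C4 forming ahead of O1–C2. The closest known reactions are the acid‑catalysed [4+2] cycloadditions of alkoxy o‑quinone methides from salicylaldehyde acetals with styrenes and their asymmetric intramolecular version with alkenols under chiral imidodiphosphoric acids; an alkenylsilane has not been used as the 2π partner. Ring C closes as the six‑membered ring of a [4+2] cycloaddition, suprafacial on both partners (if stepwise, by capture of the C2 benzylic cation by O1). C2 and C3 should come out trans because the (E)‑geometry of 11 is transferred; C4 should come out trans to C3 and cis to C2 because ring B lies endo over the diene whose benzyloxy group points outside, with the silyl group exo; the absolute sense (4R, hence 2R,3S) is set by the chiral counter‑anion that covers one face of C4, the stereocentres of the upper unit being remote and on both faces of ring B. The step needs the regioselectivity C3 to C4 and O1 to C2, which the β‑effect of silicon and the electron‑rich ring B secure by placing the developing positive charge on C2, and it needs ring closure to outrun loss of silicon, which the neighbouring phenol oxygen and the non‑nucleophilic medium favour.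

Step 9
Reactants: 14 3‑silyl‑4‑benzyloxyflavan cycloadduct
Product: 15 flavan‑3‑ol 4‑benzyl ether
Conditions: 30% H2O2, KF, KHCO3, THF/MeOH, rt → 40 °C
Reagents that add atoms: hydrogen peroxide, OO
Why: Tamao oxidation, made possible by the Si–O bond of the disiloxane, in which C3 migrates from silicon to oxygen with retention, so that the 3‑OH should stand trans to ring B and to the 4‑benzyloxy group as known for β‑alkoxy silanes.

Step 10
Reactants: 15 flavan‑3‑ol 4‑benzyl ether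
Product: 16 CNP0205451.4
Conditions: H2 (1 atm), Pd(OH)2/C, THF/MeOH, rt; filtration under argon
Reagents that add atoms: none
Why: Catalytic hydrogenolysis of the ten benzyl ethers, in which the PhCH2–O bond of the lower 4‑O‑benzyl group should cleave in preference to the hindered ring C4–O bond, the reaction being stopped at completion so that no stereocentre is touched.

**Compound list**

1 | (+)‑dihydrorobinetin, (2R,3R)‑3,7‑dihydroxy‑2‑(3,4,5‑trihydroxyphenyl)chroman‑4‑one | Oc1ccc2c(c1)O[C@H](c1cc(O)c(O)c(O)c1)[C@@H](O)C2=O | starting material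
2 | (2R,3R)‑7‑(benzyloxy)‑3‑hydroxy‑2‑[3,4,5‑tris(benzyloxy)phenyl]chroman‑4‑one | c1ccccc1COc1ccc2c(c1)O[C@H](c1cc(OCc3ccccc3)c(OCc3ccccc3)c(OCc3ccccc3)c1)[C@@H](O)C2=O | intermediate
3 | (2R,3S,4R)‑7‑(benzyloxy)‑2‑[3,4,5‑tris(benzyloxy)phenyl]chromane‑3,4‑diol (2,3‑trans‑3,4‑trans) | c1ccccc1COc1ccc2c(c1)O[C@H](c1cc(OCc3ccccc3)c(OCc3ccccc3)c(OCc3ccccc3)c1)[C@@H](O)[C@@H]2O | intermediate
4 | 5‑bromo‑1,2,3‑trimethoxybenzene | COc1cc(Br)cc(OC)c1OC | starting material
5 | 5‑bromobenzene‑1,2,3‑triol (5‑bromopyrogallol) | Oc1cc(Br)cc(O)c1O | intermediate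
6 | (2R,3S,4S)‑7‑(benzyloxy)‑4‑(6‑bromo‑2,3,4‑trihydroxyphenyl)‑2‑[3,4,5‑tris(benzyloxy)phenyl]chroman‑3‑ol | c1ccccc1COc1ccc2c(c1)O[C@H](c1cc(OCc3ccccc3)c(OCc3ccccc3)c(OCc3ccccc3)c1)[C@@H](O)[C@@H]2c1c(Br)cc(O)c(O)c1O | intermediate
7 | (2R,3S,4S)‑3,7‑bis(benzyloxy)‑4‑[6‑bromo‑2,3,4‑tris(benzyloxy)phenyl]‑2‑[3,4,5‑tris(benzyloxy)phenyl]chromane | c1ccccc1COc1ccc2c(c1)O[C@H](c1cc(OCc3ccccc3)c(OCc3ccccc3)c(OCc3ccccc3)c1)[C@@H](OCc1ccccc1)[C@@H]2c1c(Br)cc(OCc3ccccc3)c(OCc3ccccc3)c1OCc1ccccc1 | intermediate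
8 | ethynyltrimethylsilane | C#C[Si](C)(C)C | starting material
9 | (2R,3S,4S)‑3,7‑bis(benzyloxy)‑4‑{2,3,4‑tris(benzyloxy)‑6‑[(trimethylsilyl)ethynyl]phenyl}‑2‑[3,4,5‑tris(benzyloxy)phenyl]chromane | c1ccccc1COc1ccc2c(c1)O[C@H](c1cc(OCc3ccccc3)c(OCc3ccccc3)c(OCc3ccccc3)c1)[C@@H](OCc1ccccc1)[C@@H]2c1c(C#C[Si](C)(C)C)cc(OCc3ccccc3)c(OCc3ccccc3)c1OCc1ccccc1 | intermediate (not isolated)
10 | (2R,3S,4S)‑3,7‑bis(benzyloxy)‑4‑[6‑ethynyl‑2,3,4‑tris(benzyloxy)phenyl]‑2‑[3,4,5‑tris(benzyloxy)phenyl]chromane | c1ccccc1COc1ccc2c(c1)O[C@H](c1cc(OCc3ccccc3)c(OCc3ccccc3)c(OCc3ccccc3)c1)[C@@H](OCc1ccccc1)[C@@H]2c1c(C#C)cc(OCc3ccccc3)c(OCc3ccccc3)c1OCc1ccccc1 | intermediate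
11 | (2R,3S,4S)‑3,7‑bis(benzyloxy)‑4‑{2,3,4‑tris(benzyloxy)‑6‑[(E)‑2‑(1,1,3,3,3‑pentamethyldisiloxan‑1‑yl)ethenyl]phenyl}‑2‑[3,4,5‑tris(benzyloxy)phenyl]chromane | c1ccccc1COc1ccc2c(c1)O[C@H](c1cc(OCc3ccccc3)c(OCc3ccccc3)c(OCc3ccccc3)c1)[C@@H](OCc1ccccc1)[C@@H]2c1c(/C=C/[Si](C)(C)O[Si](C)(C)C)cc(OCc3ccccc3)c(OCc3ccccc3)c1OCc1ccccc1 | intermediate
12 | 4‑(benzyloxy)‑2‑hydroxybenzaldehyde | O=Cc1ccc(OCc2ccccc2)cc1O | starting material
13 | (6E)‑3‑(benzyloxy)‑6‑[(benzyloxy)methylidene]cyclohexa‑2,4‑dien‑1‑one (o‑quinone methide; formed as its protonated oxocarbenium form) | O=C1C=C(OCc2ccccc2)C=C/C1=C\OCc1ccccc1 | intermediate (not isolated)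
14 | (2R,3S,4S)‑3,7‑bis(benzyloxy)‑4‑{2,3,4‑tris(benzyloxy)‑6‑[(2R,3S,4R)‑4,7‑bis(benzyloxy)‑3‑(1,1,3,3,3‑pentamethyldisiloxan‑1‑yl)chroman‑2‑yl]phenyl}‑2‑[3,4,5‑tris(benzyloxy)phenyl]chromane | c1ccccc1COc1ccc2c(c1)O[C@H](c1cc(OCc3ccccc3)c(OCc3ccccc3)c(OCc3ccccc3)c1)[C@@H](OCc1ccccc1)[C@@H]2c1c([C@H]4Oc5cc(OCc6ccccc6)ccc5[C@@H](OCc6ccccc6)[C@@H]4[Si](C)(C)O[Si](C)(C)C)cc(OCc3ccccc3)c(OCc3ccccc3)c1OCc1ccccc1 | intermediate
15 | (2R,3S,4R)‑4,7‑bis(benzyloxy)‑2‑{3,4,5‑tris(benzyloxy)‑2‑[(2R,3S,4S)‑3,7‑bis(benzyloxy)‑2‑[3,4,5‑tris(benzyloxy)phenyl]chroman‑4‑yl]phenyl}chroman‑3‑ol | c1ccccc1COc1ccc2c(c1)O[C@H](c1cc(OCc3ccccc3)c(OCc3ccccc3)c(OCc3ccccc3)c1)[C@@H](OCc1ccccc1)[C@@H]2c1c([C@H]4Oc5cc(OCc6ccccc6)ccc5[C@@H](OCc6ccccc6)[C@@H]4O)cc(OCc3ccccc3)c(OCc3ccccc3)c1OCc1ccccc1 | intermediate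
16 | CNP0205451.4, (2R,3S,4R)‑2‑{3,4,5‑trihydroxy‑2‑[(2R,3S,4S)‑3,7‑dihydroxy‑2‑(3,4,5‑trihydroxyphenyl)chroman‑4‑yl]phenyl}chromane‑3,4,7‑triol | Oc1ccc2c(c1)O[C@H](c1cc(O)c(O)c(O)c1)[C@@H](O)[C@@H]2c1c([C@H]2Oc3cc(O)ccc3[C@@H](O)[C@@H]2O)cc(O)c(O)c1O | target

**Totals and risks**

Total step count: 10 steps. Longest linear sequence: 9 steps (steps 1, 2, 4, 5, 6, 7, 8, 9 and 10, from 1 to 16).

Steps most likely to fail:

1. Step 8 (Proposed new method). The silyl group may be lost from the β‑silyl benzylic cation before O1 closes onto C2. The acid may protodesilylate 11. The chiral anion may discriminate the faces of C4 poorly with so large a dienophile. The fallback uses known reaction types that make the same two bonds in one operation; it sets out from aryl bromide 7 and comes back at 15. Heck reaction of 7 with acrolein diethyl acetal (Pd(OAc)2, nBu4NOAc, K2CO3, KCl, DMF, 90 °C; dilute HCl) should give the (E)‑cinnamaldehyde F1. Aminocatalytic domino oxa‑Michael/aldol condensation of F1 with 12 ((S)‑α,α‑diphenylprolinol trimethylsilyl ether, 2‑nitrobenzoic acid, toluene, rt) should give the (2R)‑2H‑chromene‑3‑carbaldehyde F2, the phenol adding to the face of the iminium ion that the catalyst leaves open. Decarbonylation with RhCl(PPh3)3 (toluene, 100 °C) should give the flav‑3‑ene F3. Dimethyldioxirane (acetone, −20 °C) should epoxidise anti to ring B to the 3,4‑epoxide F4, which benzyl alcohol should open at the benzylic C4 with inversion to give 15.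

2. Step 4. The C4 cation may be captured by ring A of un‑ionised 3 (self‑condensation), 5 may be alkylated twice, or attack may occur syn to the 3‑OH.

3. Step 10. Hydrogenolysis may occur on the ring side of the lower C4–O–benzyl ether, or the freed C4–OH may be reduced further, which removes the C4 oxygen; the two alkyl benzyl ethers may also cleave slowly. The fallback sets out from 11 and comes back at 16, with the C4 oxygen carrying allyl instead of benzyl. Step 8 run with allyl alcohol should give the 4‑O‑allyl cycloadduct F5. Tamao oxidation as in step 9 should give the allyl ether alcohol F6. Isomerisation of the allyl ether with Ir(cod)(PMePh2)2PF6 (activated with H2, THF) and hydrolysis of the propenyl ether (HgCl2, HgO, aqueous acetone) should give the 3,4‑diol F7. Hydrogenolysis as in step 10 then has only aryl and one alkyl benzyl ether to cleave and no benzylic ether at the lower C4.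

**Further compounds**

F1 | step 8 | (2E)‑3‑{3,4,5‑tris(benzyloxy)‑2‑[(2R,3S,4S)‑3,7‑bis(benzyloxy)‑2‑[3,4,5‑tris(benzyloxy)phenyl]chroman‑4‑yl]phenyl}prop‑2‑enal | c1ccccc1COc1ccc2c(c1)O[C@H](c1cc(OCc3ccccc3)c(OCc3ccccc3)c(OCc3ccccc3)c1)[C@@H](OCc1ccccc1)[C@@H]2c1c(/C=C/C=O)cc(OCc3ccccc3)c(OCc3ccccc3)c1OCc1ccccc1
F2 | step 8 | (2R)‑7‑(benzyloxy)‑2‑{3,4,5‑tris(benzyloxy)‑2‑[(2R,3S,4S)‑3,7‑bis(benzyloxy)‑2‑[3,4,5‑tris(benzyloxy)phenyl]chroman‑4‑yl]phenyl}‑2H‑chromene‑3‑carbaldehyde | c1ccccc1COc1ccc2c(c1)O[C@H](c1cc(OCc3ccccc3)c(OCc3ccccc3)c(OCc3ccccc3)c1)[C@@H](OCc1ccccc1)[C@@H]2c1c([C@H]4Oc5cc(OCc6ccccc6)ccc5C=C4C=O)cc(OCc3ccccc3)c(OCc3ccccc3)c1OCc1ccccc1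
F3 | step 8 | (2S)‑7‑(benzyloxy)‑2‑{3,4,5‑tris(benzyloxy)‑2‑[(2R,3S,4S)‑3,7‑bis(benzyloxy)‑2‑[3,4,5‑tris(benzyloxy)phenyl]chroman‑4‑yl]phenyl}‑2H‑chromene (flav‑3‑ene, same arrangement in space at C2 as in F2) | c1ccccc1COc1ccc2c(c1)O[C@H](c1cc(OCc3ccccc3)c(OCc3ccccc3)c(OCc3ccccc3)c1)[C@@H](OCc1ccccc1)[C@@H]2c1c([C@H]4Oc5cc(OCc6ccccc6)ccc5C=C4)cc(OCc3ccccc3)c(OCc3ccccc3)c1OCc1ccccc1
F4 | step 8 | 3,4‑epoxide of F3 with the oxirane oxygen anti to ring B, (2R,3S,4S) in flavan numbering | c1ccccc1COc1ccc2c(c1)O[C@H](c1cc(OCc3ccccc3)c(OCc3ccccc3)c(OCc3ccccc3)c1)[C@@H](OCc1ccccc1)[C@@H]2c1c([C@H]4Oc5cc(OCc6ccccc6)ccc5[C@@H]6O[C@H]46)cc(OCc3ccccc3)c(OCc3ccccc3)c1OCc1ccccc1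
F5 | step 10 | (2R,3S,4S)‑3,7‑bis(benzyloxy)‑4‑{2,3,4‑tris(benzyloxy)‑6‑[(2R,3S,4R)‑7‑(benzyloxy)‑3‑(1,1,3,3,3‑pentamethyldisiloxan‑1‑yl)‑4‑(prop‑2‑en‑1‑yloxy)chroman‑2‑yl]phenyl}‑2‑[3,4,5‑tris(benzyloxy)phenyl]chromane | c1ccccc1COc1ccc2c(c1)O[C@H](c1cc(OCc3ccccc3)c(OCc3ccccc3)c(OCc3ccccc3)c1)[C@@H](OCc1ccccc1)[C@@H]2c1c([C@H]4Oc5cc(OCc6ccccc6)ccc5[C@@H](OCC=C)[C@@H]4[Si](C)(C)O[Si](C)(C)C)cc(OCc3ccccc3)c(OCc3ccccc3)c1OCc1ccccc1
F6 | step 10 | (2R,3S,4R)‑7‑(benzyloxy)‑4‑(prop‑2‑en‑1‑yloxy)‑2‑{3,4,5‑tris(benzyloxy)‑2‑[(2R,3S,4S)‑3,7‑bis(benzyloxy)‑2‑[3,4,5‑tris(benzyloxy)phenyl]chroman‑4‑yl]phenyl}chroman‑3‑ol | c1ccccc1COc1ccc2c(c1)O[C@H](c1cc(OCc3ccccc3)c(OCc3ccccc3)c(OCc3ccccc3)c1)[C@@H](OCc1ccccc1)[C@@H]2c1c([C@H]4Oc5cc(OCc6ccccc6)ccc5[C@@H](OCC=C)[C@@H]4O)cc(OCc3ccccc3)c(OCc3ccccc3)c1OCc1ccccc1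
F7 | step 10 | (2R,3S,4R)‑7‑(benzyloxy)‑2‑{3,4,5‑tris(benzyloxy)‑2‑[(2R,3S,4S)‑3,7‑bis(benzyloxy)‑2‑[3,4,5‑tris(benzyloxy)phenyl]chroman‑4‑yl]phenyl}chromane‑3,4‑diol | c1ccccc1COc1ccc2c(c1)O[C@H](c1cc(OCc3ccccc3)c(OCc3ccccc3)c(OCc3ccccc3)c1)[C@@H](OCc1ccccc1)[C@@H]2c1c([C@H]4Oc5cc(OCc6ccccc6)ccc5[C@@H](O)[C@@H]4O)cc(OCc3ccccc3)c(OCc3ccccc3)c1OCc1ccccc1
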